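The numbers were set for the occasion; no experiment stands behind them.

If this run is repeated, the figure to hold the reading against is the share of free monomer that the protic impurity leaves for the chains.

free monomer 0.50 mM (fed, over 25 s); protic impurity 0.0100 mM; initiator 5.1 mol%; time 8.0 min

    free monomer + initiator → living end + monomer in chains (k1 = 3930 /M/s)
    free monomer + living end → monomer in chains + living end, rate k2*[living end]*[free monomer] (k2 = 1850 /M/s)
    protic impurity + free monomer → quenched substrate (k3 = 2920 /M/s)

* the state of affairs at 8.0 min: stopped, and by what, or still going (it is still moving / all of the free monomer has reacted / no working catalyst is left)
* the monomer in chains standing at 8.0 min, as a percentage of the free monomer charged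

- the reaction counts as stopped when no species that holds the free monomer changes by six tenths of a point or more over the second half of the time
- run time (flask): 8.0 min

Each protic impurity takes one free monomer into quenched substrate, while firing and growth both put monomer into chains. So once impurity and free monomer have reacted, the chains hold 98.0% of the charge, and this share is the yield ceiling.

The reckoning by hand then climbs a ladder of times. Fed monomer rises in step with time, and integrating the rate of a minor charge against that rise gives a time scale of the square root of twice the feed time over rate constant times charge. This is 5.04 s for the initiator and 5.85 s for the impurity, both shorter than the feed of 25 s. This reckoning then gives the flask living ends equal to the initiator charge, 0.0255 mM, and once the feed has ended, free monomer decays pseudo-first-order with a half-life of 14.7 s. After the feed, the run holds 31.0 such half-lives, so this reckoning expects the free monomer to have reacted and the chains to stand at the ceiling.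

The forecast states that all of the free monomer has reacted, with 98% in chains, holding that “everything else ends up in chains”. The simulation states that all of the free monomer has reacted, with 98.0% in chains.

In this flask, quenching has half its turnover behind it at 0.0893 min, earlier than growth at 0.488 min. Quenched substrate already reads 2.00% at the end of the feed and 2.00% at 8.00 min, while the chains climb from 41.2% to 98.0%, the ceiling of 98.0%.

In the neighbour flask with 0.12 mM of free monomer, the same amount of protic impurity and the same initiator loading, the ceiling falls to 91.7%. That neighbour gives 91.2%, with 8.33% quenched substrate and 0.45% free monomer still there at 8.00 min.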